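**Retrosynthetic overview**
- The target comes from acidic MOM removal of a MOM-protected flavone. The flavone comes from the O1–C2 bond: an oxidative 6-endo oxa-Michael closure of a 2'-hydroxychalcone (C–O bond, key step). The pyranone C ring is the only ring made and is formed last.
- The chalcone comes from a Claisen–Schmidt condensation of a protected benzyl-phloroacetophenone with isovanillin (B ring bought).
- The protected ketone comes from regioselective tris-MOM protection that leaves only the benzyl-flanked OH free; this decides 8-benzyl over 6-benzyl in the ring closure.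
- The benzyl-phloroacetophenone comes from Friedel–Crafts p-hydroxybenzylation of phloroacetophenone with 4-hydroxybenzyl alcohol (A ring and benzyl ring bought).

Assumption: the target has no stereocentre (it is achiral), so no enantiocontrol is needed; the only stereo-element on the way is the E-alkene of the chalcone.

**Step 1**
Reactants: 1 2,4,6-trihydroxyacetophenone; 2 4-hydroxybenzyl alcohol
Product: 3 1-[2,4,6-trihydroxy-3-(4-hydroxybenzyl)phenyl]ethanone
Conditions: 1 (3 equiv), 2 added over 2 h, TsOH·H2O (10 mol%), 1,4-dioxane, 60 °C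
Reagents that add atoms: none
Why: Friedel–Crafts benzylation in which acid ionises 2 to its p-quinone methide/benzylic cation, captured by C3 (equivalent to C5) of the phloroglucinol ring, with excess 1 and slow addition limiting bis-benzylation and self-condensation of 2; no stereocentre is formed.

**Step 2**
Reactants: 3 1-[2,4,6-trihydroxy-3-(4-hydroxybenzyl)phenyl]ethanone
Product: 4 1-{2-hydroxy-4,6-bis(methoxymethoxy)-3-[4-(methoxymethoxy)benzyl]phenyl}ethanone
Conditions: MOMCl (3.5 equiv), i-Pr2NEt (5 equiv), CH2Cl2, 0 °C → rt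
Reagents that add atoms: chloromethyl methyl ether (MOMCl), COCCl
Why: Williamson-type O-alkylation (MOM protection) of the three accessible phenols, while the 2-OH, buttressed between the benzyl and acetyl groups and held in the C=O hydrogen bond, stays free, as expected from steric and chelation grounds for partial alkylation of 3-C-alkylphloroacetophenones; no stereocentre is formed.

**Step 3**
Reactants: 4 1-{2-hydroxy-4,6-bis(methoxymethoxy)-3-[4-(methoxymethoxy)benzyl]phenyl}ethanone; 5 isovanillin (3-hydroxy-4-methoxybenzaldehyde)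
Product: 6 (E)-3-(3-hydroxy-4-methoxyphenyl)-1-{2-hydroxy-4,6-bis(methoxymethoxy)-3-[4-(methoxymethoxy)benzyl]phenyl}prop-2-en-1-one
Conditions: 5 (1.3 equiv), KOH (50% aq, 10 equiv), EtOH, rt, 48 h; then 1 M HCl to pH 5, 0 °C
Reagents that add atoms: none
Why: Claisen–Schmidt aldol condensation whose E1cB dehydration gives the thermodynamically favoured E-enone; the MOM ethers are base-stable and the meta-phenoxide of 5 does not deactivate its aldehyde.

**Step 4**
Reactants: 6 (E)-3-(3-hydroxy-4-methoxyphenyl)-1-{2-hydroxy-4,6-bis(methoxymethoxy)-3-[4-(methoxymethoxy)benzyl]phenyl}prop-2-en-1-one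
Product: 10 5,7-dihydroxy-8-(4-hydroxybenzyl)-2-(3-hydroxy-4-methoxyphenyl)-4H-chromen-4-one, via flavanone 7 (not isolated), via 3-bromoflavanone 8 (not isolated), via tris-MOM flavone 9 (not isolated)
Conditions: DBU (2.5 equiv), BrCCl3 (1.15 equiv, added over 1 h), MeCN, 0 → 40 °C, N2, dark; then MeOH, 3 M HCl, 55 °C (one pot)
Reagents that add atoms: none
Why: Proposed new method: a halogen-transfer-interrupted oxa-Michael annulation, in which DBU turns the single free phenol (the one next to the benzyl group) into a phenoxide that closes 6-endo-trig onto the enone to form the O1–C2 bond, the C3 enolate so formed is captured by halophilic Br+ transfer from BrCCl3 (CCl3− is protonated to CHCl3) and DBU then removes HBr from the 3-bromoflavanone, the irreversible bromination/elimination draining the reversible cyclisation; the medium stays basic so the 5-OMOM group stays on and the ring oxygen cannot switch to give the 6-benzyl isomer, BrCCl3 is not expected to halogenate the electron-rich rings as I2, NBS or Br2 would, the transient C2/C3 stereocentres are erased (the target is achiral), and ordinary HCl/MeOH acetal methanolysis then removes the three MOM groups; the closest known reaction types are the DBU/BrCCl3 dehydrogenation of oxazolines and thiazolines to azoles, the iodine/pyridine dehydrogenation of flavanones and the I2/DMSO cyclisation of 2'-hydroxychalcones.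

**Compound list**
1 | 2,4,6-trihydroxyacetophenone (phloroacetophenone) | CC(=O)c1c(O)cc(O)cc1O | starting material
2 | 4-hydroxybenzyl alcohol | OCc1ccc(O)cc1 | starting material
3 | 1-[2,4,6-trihydroxy-3-(4-hydroxybenzyl)phenyl]ethanone | CC(=O)c1c(O)cc(O)c(Cc2ccc(O)cc2)c1O | intermediate
4 | 1-{2-hydroxy-4,6-bis(methoxymethoxy)-3-[4-(methoxymethoxy)benzyl]phenyl}ethanone | CC(=O)c1c(OCOC)cc(OCOC)c(Cc2ccc(OCOC)cc2)c1O | intermediate
5 | isovanillin (3-hydroxy-4-methoxybenzaldehyde) | COc1ccc(C=O)cc1O | starting material
6 | (E)-3-(3-hydroxy-4-methoxyphenyl)-1-{2-hydroxy-4,6-bis(methoxymethoxy)-3-[4-(methoxymethoxy)benzyl]phenyl}prop-2-en-1-one | COc1ccc(/C=C/C(=O)c2c(OCOC)cc(OCOC)c(Cc3ccc(OCOC)cc3)c2O)cc1O | intermediate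
7 | racemic 2-(3-hydroxy-4-methoxyphenyl)-5,7-bis(methoxymethoxy)-8-[4-(methoxymethoxy)benzyl]chroman-4-one (present in the flask mainly as its C3 enolate) | COc1ccc(C2CC(=O)c3c(OCOC)cc(OCOC)c(Cc4ccc(OCOC)cc4)c3O2)cc1O | intermediate
8 | 3-bromo-2-(3-hydroxy-4-methoxyphenyl)-5,7-bis(methoxymethoxy)-8-[4-(methoxymethoxy)benzyl]chroman-4-one (racemic, cis/trans mixture) | COc1ccc(C2Oc3c(Cc4ccc(OCOC)cc4)c(OCOC)cc(OCOC)c3C(=O)C2Br)cc1O | intermediate
9 | 2-(3-hydroxy-4-methoxyphenyl)-5,7-bis(methoxymethoxy)-8-[4-(methoxymethoxy)benzyl]-4H-chromen-4-one | COc1ccc(-c2cc(=O)c3c(OCOC)cc(OCOC)c(Cc4ccc(OCOC)cc4)c3o2)cc1O | intermediate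
10 | 5,7-dihydroxy-8-(4-hydroxybenzyl)-2-(3-hydroxy-4-methoxyphenyl)-4H-chromen-4-one (achiral) | COc1ccc(-c2cc(=O)c3c(O)cc(O)c(Cc4ccc(O)cc4)c3o2)cc1O | target

**Totals**
Total step count: 4. Longest linear sequence: 4 (1 → 3 → 4 → 6 → 10).

**Steps most likely to fail, with fallbacks**

Step 4 (the proposed new step). The enolate capture may be too slow, over-bromination may give some 3-bromoflavone, or BrCCl3 may brominate a phenoxide ring. The fallback uses known chemistry at the acyl oxidation level and sets out from compound 4. Commercial methyl isovanillate is protected (MOMCl, i-Pr2NEt) to methyl 4-methoxy-3-(methoxymethoxy)benzoate F4. Claisen condensation of the dianion of 4 (LiHMDS 3.5 equiv, THF, −78 °C → rt) with F4 gives 1-{2-hydroxy-4,6-bis(methoxymethoxy)-3-[4-(methoxymethoxy)benzyl]phenyl}-3-[4-methoxy-3-(methoxymethoxy)phenyl]propane-1,3-dione F5. Acid-catalysed cyclodehydration (TsOH cat., toluene, 80 °C) through its only free phenol gives 5,7-bis(methoxymethoxy)-8-[4-(methoxymethoxy)benzyl]-2-[4-methoxy-3-(methoxymethoxy)phenyl]-4H-chromen-4-one F6. Treatment with 3 M HCl/MeOH at 55 °C removes the MOM groups and the fallback comes back to the route at compound 10.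

Step 2. The alkylation may not discriminate fully between the two ortho hydroxyls; the wrong tris-MOM isomer would lead to the 6-benzyl flavone. The fallback sets out from compound 3. Exhaustive protection (NaH, MOMCl, DMF, 0 °C → rt) gives 1-{2,4,6-tris(methoxymethoxy)-3-[4-(methoxymethoxy)benzyl]phenyl}ethanone F3. One ortho MOM group is then removed with carbonyl assistance (cat. I2, MeOH, rt, stopped at mono-cleavage). The MOM flanked by both the benzyl and the acetyl group is twisted out of plane and should be cleaved first, though selectivity between the two ortho MOM groups is not established and the regiochemistry of the product would need checking (HMBC/NOE). The fallback comes back at compound 4.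

Step 1. Bis-benzylation of 1 and oligomerisation of 2 may hold the yield down. The fallback reverses the order and sets out from compound 2. Friedel–Crafts benzylation of commercial phloroglucinol (5 equiv, TsOH cat., dioxane, 60 °C; excess washed out with water) gives 2-(4-hydroxybenzyl)benzene-1,3,5-triol F1. Hoesch acylation (MeCN, ZnCl2, HCl gas, Et2O, 0 °C) gives 1-[2,4,6-trihydroxy-3-(4-hydroxybenzyl)phenyl]ethan-1-iminium chloride F2, which is not isolated. The two free ring positions of F1 are equivalent, and the Hoesch reaction touches only the phloroglucinol ring and stops at mono-acylation. Hydrolysis in hot water comes back at compound 3.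

**Further compounds**
F1 | step 1 | 2-(4-hydroxybenzyl)benzene-1,3,5-triol | Oc1ccc(Cc2c(O)cc(O)cc2O)cc1
F2 | step 1 | 1-[2,4,6-trihydroxy-3-(4-hydroxybenzyl)phenyl]ethan-1-iminium chloride | CC(=[NH2+])c1c(O)cc(O)c(Cc2ccc(O)cc2)c1O.[Cl-]
F3 | step 2 | 1-{2,4,6-tris(methoxymethoxy)-3-[4-(methoxymethoxy)benzyl]phenyl}ethanone | CC(=O)c1c(OCOC)cc(OCOC)c(Cc2ccc(OCOC)cc2)c1OCOC
F4 | step 4 | methyl 4-methoxy-3-(methoxymethoxy)benzoate | COC(=O)c1ccc(OC)c(OCOC)c1
F5 | step 4 | 1-{2-hydroxy-4,6-bis(methoxymethoxy)-3-[4-(methoxymethoxy)benzyl]phenyl}-3-[4-methoxy-3-(methoxymethoxy)phenyl]propane-1,3-dione | COc1ccc(C(=O)CC(=O)c2c(OCOC)cc(OCOC)c(Cc3ccc(OCOC)cc3)c2O)cc1OCOC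
F6 | step 4 | 5,7-bis(methoxymethoxy)-8-[4-(methoxymethoxy)benzyl]-2-[4-methoxy-3-(methoxymethoxy)phenyl]-4H-chromen-4-one | COc1ccc(-c2cc(=O)c3c(OCOC)cc(OCOC)c(Cc4ccc(OCOC)cc4)c3o2)cc1OCOC
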